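## Retrosynthetic overview

- The butenolide ring is made last, by Pd-catalysed carbonylative lactonisation of a 13-iodo-12-ene-14,15-diol. That vinyl iodide comes from syn-hydrostannation/iodination of a C12≡C13 alkyne.
- C14 is taken from D-glyceraldehyde acetonide (chiral pool), carried in as a terminal alkyne.
- Rings A and B are formed in one step (A first, then B) by a Mn(III)/Cu(II) oxidative radical bicyclisation of an α-methyl β-keto ester polyene. The Cu(II) termination gives the 8(17)-exocyclic alkene, and a (+)-8-phenylmenthyl ester sets the absolute configuration.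
- LiAlH4 then converts the 3-ketone and C19 ester into the 3,19-diol and releases the auxiliary.
- The polyene comes from geranyl bromide, the chiral alkyne and a 2-methylacetoacetate dianion.

Assumption: the auxiliary shields the radical face as in the usual anti-to-phenyl model, so (+)-8-phenylmenthol gives the ent (10α-methyl) series; this sense is reasoned, not verified, and if it is opposite the commercial (−)-auxiliary is substituted with no other change.

Labdane numbering is used for the decalin intermediates.

## Route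

**Step 1**
Reactants: 1, (R)-2,2-dimethyl-1,3-dioxolane-4-carbaldehyde; 2, dimethyl (1-diazo-2-oxopropyl)phosphonate
Product: 3, (S)-4-ethynyl-2,2-dimethyl-1,3-dioxolane
Conditions: K2CO3, MeOH, 0 °C → rt
Reagents that add atoms: reactant 2, CC(=O)C(=[N+]=[N-])P(=O)(OC)OC (supplies the terminal alkyne carbon, C12)
Why: Ohira–Bestmann (Seyferth–Gilbert) homologation; the C–O stereocentre (future C14) is not touched, and R→S is only a CIP priority change.

**Step 2**
Reactants: 3; 4, geranyl bromide
Product: 5, (S)-4-[(4E)-5,9-dimethyldeca-4,8-dien-1-yn-1-yl]-2,2-dimethyl-1,3-dioxolane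
Conditions: CuI, Cs2CO3, NaI, DMF, rt
Reagents that add atoms: none
Why: Copper-acetylide SN2 allylation gives the skipped enyne (C11–C12 bond) with the E-alkene retained.

**Step 3**
Reactants: 5
Product: 6, (2E,6E)-10-[(4S)-2,2-dimethyl-1,3-dioxolan-4-yl]-2,6-dimethyldeca-2,6-dien-9-yn-1-ol
Conditions: SeO2 (cat.), t-BuOOH, salicylic acid, CH2Cl2, 0 °C → rt; then NaBH4, MeOH, 0 °C
Reagents that add atoms: selenium dioxide, O=[Se]=O (oxygen transfer); tert-butyl hydroperoxide, CC(C)(C)OO (terminal oxidant)
Why: Catalytic SeO2 allylic oxidation (ene/[2,3] sequence) hydroxylates the E-methyl of the terminal isopropylidene, fixing the E geometry of the future C10=C5 alkene; NaBH4 returns any over-oxidised enal.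

**Step 4**
Reactants: 6
Product: 7, (4S)-4-[(4E,8E)-10-bromo-5,9-dimethyldeca-4,8-dien-1-yn-1-yl]-2,2-dimethyl-1,3-dioxolane
Conditions: MsCl, Et3N, CH2Cl2, −40 °C; then LiBr, THF, 0 °C
Reagents that add atoms: lithium bromide, [Li+].[Br-]
Why: SN2 displacement of the allylic mesylate under neutral conditions that spare the acetonide and alkene geometry.

**Step 5**
Reactants: 8, (+)-8-phenylmenthol [(1S,2R,5S)-5-methyl-2-(2-phenylpropan-2-yl)cyclohexan-1-ol]; 9, ethyl 2-methyl-3-oxobutanoate
Product: 10, (1S,2R,5S)-5-methyl-2-(2-phenylpropan-2-yl)cyclohexyl 2-methyl-3-oxobutanoate (α-epimer mixture)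
Conditions: DMAP (cat.), toluene, reflux (−EtOH)
Reagents that add atoms: none
Why: DMAP-catalysed β-keto ester transesterification via the acylketene; the α-centre is irrelevant because it becomes a planar radical.

**Step 6**
Reactants: 10; 7
Product: 11, (+)-8-phenylmenthyl (6E,10E)-14-[(4S)-2,2-dimethyl-1,3-dioxolan-4-yl]-2,6,10-trimethyl-3-oxotetradeca-6,10-dien-13-ynoate
Conditions: NaH, THF, 0 °C; n-BuLi, 0 °C; then 7, 0 °C → rt
Reagents that add atoms: none
Why: Weiler dianion alkylation; the more reactive γ-carbanion attacks the allylic bromide (C1–C2 bond).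

**Step 7**
Reactants: 11
Product: 12, (+)-8-phenylmenthyl (4S,5S,9R,10S)-9-{3-[(4S)-2,2-dimethyl-1,3-dioxolan-4-yl]prop-2-yn-1-yl}-3-oxo-trans-decalin ester. It has the 8(17)-exocyclic methylene, C4 equatorial CH3 and axial CO2R* (cis to the C10 methyl), H-5 trans to the C10 methyl, and the C9 chain equatorial.
Conditions: Mn(OAc)3·2H2O (2.2 equiv), Cu(OAc)2·H2O (1 equiv), degassed AcOH, rt; chromatographic removal of the minor diastereomer and endocyclic alkene isomers
Reagents that add atoms: none
Why: Mn(III)-based oxidative radical polyene cyclisation (6-endo, 6-endo). The chair–chair transition state gives the trans-decalin with the C9 chain equatorial. The non-chelated W-shaped keto-ester radical places the ester axial at C4. The auxiliary's phenyl group blocks one radical face and so sets C4, and through it C5, C10 and C9. Cu(II) oxidises the tertiary C8 radical by β-hydride elimination from the methyl group, giving the exocyclic alkene.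

**Step 8**
Reactants: 12
Product: 13, (3R,4R,5S,9R,10S)-3-hydroxy-4-(hydroxymethyl) decalin with the alkynyl acetonide side chain (14S) unchanged; auxiliary 8 is recovered
Conditions: LiAlH4, THF, 0 °C → reflux
Reagents that add atoms: none
Why: Hydride reduction; axial attack on the C3 ketone from the face opposite the axial C4 ester and C10 methyl gives the equatorial 3-OH (3R), and the hindered ester is reduced to the C19 CH2OH.

**Step 9**
Reactants: 13
Product: 14, the (3R,4R,5S,9R,10S,14S)-12-yne-3,14,15,19-tetraol
Conditions: AcOH/H2O (3:1), 40 °C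
Reagents that add atoms: none
Why: Mild acetal hydrolysis; the exocyclic alkene and the stereocentres are unaffected.

**Step 10**
Reactants: 14
Product: 15, the (12E)-13-iodo-12-ene-3,14,15,19-tetraol (C11 and C14 cis across the alkene)
Conditions: PdCl2(PPh3)2 (5 mol %), Bu3SnH, THF, 0 °C; then I2, CH2Cl2, 0 °C
Reagents that add atoms: iodine, II (Bu3SnH supplies only the C12 hydrogen; tin is lost)
Why: Pd-catalysed syn-hydrostannation places tin on the alkyne carbon next to the propargylic hydroxyl, and iododestannylation proceeds with retention, so the alkene geometry is set here.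

**Step 11**
Reactants: 15
Product: 16, andrographolide
Conditions: Pd(PPh3)4 (10 mol %), CO (1 atm), Et3N, MeCN, 50 °C
Reagents that add atoms: carbon monoxide, [C-]#[O+]
Why: Carbonylative lactonisation (oxidative addition, CO insertion, 5-ring capture of the acyl-Pd by the C15 hydroxyl) with retention of geometry gives the E-alkylidene β-hydroxybutyrolactone.

## Compound list

1 | (R)-2,2-dimethyl-1,3-dioxolane-4-carbaldehyde | O=C[C@H]1COC(C)(C)O1 | starting material
2 | dimethyl (1-diazo-2-oxopropyl)phosphonate | CC(=O)C(=[N+]=[N-])P(=O)(OC)OC | starting material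
3 | (S)-4-ethynyl-2,2-dimethyl-1,3-dioxolane | C#C[C@H]1COC(C)(C)O1 | intermediate
4 | geranyl bromide | CC(C)=CCC/C(C)=C/CBr | starting material
5 | (S)-4-[(4E)-5,9-dimethyldeca-4,8-dien-1-yn-1-yl]-2,2-dimethyl-1,3-dioxolane | CC(C)=CCC/C(C)=C/CC#C[C@H]1COC(C)(C)O1 | intermediate
6 | (2E,6E)-10-[(4S)-2,2-dimethyl-1,3-dioxolan-4-yl]-2,6-dimethyldeca-2,6-dien-9-yn-1-ol | OC/C(C)=C/CC/C(C)=C/CC#C[C@H]1COC(C)(C)O1 | intermediate
7 | (4S)-4-[(4E,8E)-10-bromo-5,9-dimethyldeca-4,8-dien-1-yn-1-yl]-2,2-dimethyl-1,3-dioxolane | BrC/C(C)=C/CC/C(C)=C/CC#C[C@H]1COC(C)(C)O1 | intermediate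
8 | (+)-8-phenylmenthol, (1S,2R,5S) | O[C@H]1C[C@@H](C)CC[C@@H]1C(C)(C)c1ccccc1 | starting material (recovered in step 8)
9 | ethyl 2-methyl-3-oxobutanoate | CCOC(=O)C(C)C(C)=O | starting material
10 | (+)-8-phenylmenthyl 2-methyl-3-oxobutanoate | CC(=O)C(C)C(=O)O[C@H]1C[C@@H](C)CC[C@@H]1C(C)(C)c1ccccc1 | intermediate
11 | (+)-8-phenylmenthyl (6E,10E)-14-[(4S)-dioxolanyl]-2,6,10-trimethyl-3-oxotetradeca-6,10-dien-13-ynoate | CC(C(=O)O[C@H]1C[C@@H](C)CC[C@@H]1C(C)(C)c1ccccc1)C(=O)CC/C(C)=C/CC/C(C)=C/CC#C[C@H]1COC(C)(C)O1 | intermediate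
12 | bicyclic 3-oxo C19 8-phenylmenthyl ester (4S,5S,9R,10S,14S), 8(17)-ene, 12-yne, 14,15-acetonide | C=C1CC[C@@H]2[C@](C)(C(=O)O[C@H]3C[C@@H](C)CC[C@@H]3C(C)(C)c3ccccc3)C(=O)CC[C@@]2(C)[C@@H]1CC#C[C@H]1COC(C)(C)O1 | intermediate
13 | 3,19-diol 14,15-acetonide (3R,4R,5S,9R,10S,14S) | C=C1CC[C@@H]2[C@](C)(CO)[C@H](O)CC[C@@]2(C)[C@@H]1CC#C[C@H]1COC(C)(C)O1 | intermediate
14 | 12-yne-3,14,15,19-tetraol (3R,4R,5S,9R,10S,14S) | C=C1CC[C@@H]2[C@](C)(CO)[C@H](O)CC[C@@]2(C)[C@@H]1CC#C[C@H](O)CO | intermediate
15 | (12E)-13-iodo-12-ene-3,14,15,19-tetraol | C=C1CC[C@@H]2[C@](C)(CO)[C@H](O)CC[C@@]2(C)[C@@H]1C/C=C(/I)[C@H](O)CO | intermediate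
16 | andrographolide | C=C1CC[C@@H]2[C@](C)(CO)[C@H](O)CC[C@@]2(C)[C@@H]1C/C=C1/C(=O)OC[C@H]1O | target

## Step count

Total steps: 11. Longest linear sequence: 10 (1 → 3 → 5 → 6 → 7 → 11 → 12 → 13 → 14 → 15 → 16).

## Steps most likely to fail, with fallbacks

1. **Step 7 (radical bicyclisation).** Risks are the level and sense of auxiliary control, the exo/endo alkene ratio, and acetonide survival in AcOH. Fallback: take absolute configuration from a Sharpless asymmetric epoxidation instead. A (Z)-2-methyl-2,3-epoxy alcohol ether with a C17 allylsilane terminator would undergo Lewis-acid cationic epoxy-polyene cyclisation; the stereospecific epoxide opening sets C3/C4 and the allylsilane gives the 8(17)-alkene.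

2. **Step 10 (hydrostannation regiochemistry next to a hindered, unprotected diol), and with it step 11.** Fallback: drop the alkyne/vinyl iodide end-game. Carry C12 as a masked aldehyde through the cyclisation and build the lactone by aldol condensation with (S)-3-(silyloxy)-γ-butyrolactone followed by E-selective dehydration.

3. **Step 3 (SeO2 oxidation with a second trisubstituted alkene and a doubly activated C11 methylene present).** Fallback: introduce the C1 oxygen before the alkyne. Oxidise geranyl acetate at the E-methyl, silylate, exchange acetate for bromide, couple with 3, then convert the silyl ether to the bromide 7.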